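The data come from a simulation on assumed constants; the scatter is artificial.

Take the ratio of reagent to substrate charged, 0.600: the candidate is asked to judge this flask from that ratio and its readings at 25 min.

- eta: substrate 0.40 M; reagent 0.24 M; free catalyst 60 mM; the very flask that is asked about, followed so far
- flask: substrate 0.40 M; reagent 0.240 M; free catalyst 60 mM; time 25 min

eta run (percent of the substrate charged)

| time / min | target / % | substrate / % |
|---|---|---|
| 3.00 | 20 | 69 |
| 6.00 | 34 | 57 |
| 8.00 | 38 | 48 |
| 12.0 | 33 | 44 |
| 15.0 | 31 | 40 |
| 20.0 | 22 | 40 |

(scatter of a reading: 1.5 percentage points)

- elm: at 25 min add free catalyst, 100% of the amount charged, then wait 12 min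
- cedar: at 25 min take out 90% of the target then present, then wait 12 min
- birch: at 25 min add reagent, 100% of the amount charged, then wait 12 min
- oak: change nothing and wait 12 min more

- target, in percent of the substrate first charged, at 25 min
- the option that brings most further target ("none" if no option brings more than 2 percentage points) (elm / cedar / birch / oak / none)
- target present, with what was taken out counted in, in percent of the substrate first charged, after birch
- target present, with what was taken out counted in, in percent of the substrate first charged, after oak

- target that was removed still counts
- additions bring no volume worth counting

What do the readings show first? Substrate reads 69% at 3.00 min, then 40% at 15.0 min and 40% at 20.0 min, so within a scatter of 1.5 percentage points it has stopped falling.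

Where should it stop? Suppose one reagent takes one substrate. One minus the ratio gives 40.0%: call this the stopping share, the part of the substrate charged that stays free once a one-to-one reagent has been used up. Reagent, charged at less than the substrate, is then the limiting reagent. The charges give that share and the readings show the same figure, so this is a real check.

Weak spot: a dying catalyst also stops a flask. Why not that? One recipe cannot exclude it, but a catalyst dying just at this share is a coincidence I won't bet on.

And the target? From 15.0 min to 20.0 min it reads 31% then 22% while substrate reads 40% then 40%, so over that stretch it is going somewhere unread, and waiting looks like a loss.

What restarts the flask? Free substrate stands near 0.160 M, and birch adds 0.240 M, more reagent than free substrate, a new ratio of 1.50. Above one, the reckoning gives no positive stopping share, so the remaining substrate is open again. Elm adds no reagent, and cedar protects target without turning substrate. I commit to birch.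

The forecast agrees: “This points to 1:1 reagent exhaustion, not a stalled catalyst.” It gives 16.5% at 25 min, birch as best, 25% after birch and 8% after oak.

The flask gives 18.2% at 25 min, and birch is best, with 31.7% of target after it, more than the forecast's 25%, while oak ends at 11.4%.

    reagent + free catalyst ⇌ catalyst intermediate A (K = 5.90 /M, k = 4.70 /M/s)
    substrate + catalyst intermediate A → catalyst intermediate B (k = 0.120 /M/s)
    catalyst intermediate B → catalyst intermediate C (k = 0.0360 /s)
    catalyst intermediate C → free catalyst + target (k = 0.0410 /s)
    target ⇌ isomer of the product (K = 7.20, k = 0.00120 /s)

At 25.0 min this flask holds 40.1% of its substrate free and 0.0752% of its reagent, which meets the stopping share of 40.0%. The neighbouring flask with 1.6 M of substrate and the same reagent has a stopping share of 85.0%, and it holds 85.0% of its substrate at 25.0 min.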